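(The earlier runs and the new flask were generated by integration for substances that don't exist; scatter was added.)

Every part of a substrate charge in a closed flask stands somewhere: as free substrate, as target, or in a form not read. I had the west run and a row of flasks to judge.

| flask | substrate | partner | remark | time |
|---|---|---|---|---|
| west | 0.025 M | 0.24 M | run made earlier |  |
| gamma | 0.025 M | 0.160 M |  | 20 h |
| epsilon | 0.050 M | 0.160 M |  | 20 h |
| zeta | 0.10 M | 0.160 M |  | 20 h |
| theta | 0.20 M | 0.160 M |  | 20 h |
| delta | 0.40 M | 0.160 M |  | 20 h |

- west (time / h: target / %, substrate / %): 1.50: 0, 76; 3.00: 5, 64; 5.00: 6, 56; 6.00: 9, 50; 8.00: 12, 47; 10.0: 16, 40; 12.0: 23, 36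

(scatter of a reading: 1.5 percentage points)

- "hardly changes" means that all values lie within two and a half points (for a concentration: within two and a half percent of the largest)

1. [target] at the end for gamma, epsilon, zeta, theta, delta, in this order
2. the course of these numbers from the first flask to the last (rises, then falls / rises all the way / hardly changes / falls all the way / falls, then rises)

In west at 12.0 h, the readings of free substrate, 36 %, and target, 23 %, left 41.0 % unread. Substrate loss had slowed by then, so I treated the fast step as over and took everything that was not target as one pool feeding target. I assumed that target in percent of the charge does not depend on the charge, and bracketed one number: the loss-free yield, the share of the charge standing as target at 20 h if none of it is consumed.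

The loosest upper bound is the whole charge. To tighten it, I carried on west's shrinkage of the pool from 6.00 h to 12.0 h, which gave 38.4 %, since I expected the weaker partner charge to be no faster. For the lower bound, I scaled west's 23 % by the partner ratio and let nothing form afterwards, which gave 15.3 %. So I put gamma between 0.00383 M and 0.00959 M, and delta between 0.0613 M and 0.154 M, as estimates from one scattered run.

The forecast gave 0.0075 M, 0.014 M, 0.025 M, 0.045 M and 0.07 M, a course that rises all the way, with the note that at high substrate “target grows less than proportionally”. Its gamma and delta values both stood inside my brackets.

The flasks gave 0.00531 M, 0.00947 M, 0.0152 M, 0.0204 M and 0.0195 M: the course rises, then falls.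

    substrate ⇌ open intermediate (K = 1.00, k = 0.00370 min⁻¹)
    partner → second intermediate (k = 0.00390 min⁻¹)
    open intermediate + second intermediate → target (k = 0.00730 M⁻¹ min⁻¹)
    target → over-reaction product (k = 0.00100 min⁻¹)
    substrate + target → side product (k = 0.0190 M⁻¹ min⁻¹)

In gamma, target stood at 21.3 % of the charge, between 15.3 % and 38.4 %, and its half-life by the reaction to over-reaction product, 12 h, was shorter than the 24 h by the reaction with substrate at gamma's charges, the first reaction using target 6.6 times as fast as the second at 20.0 h. In delta, the half-life of target by the reaction with substrate, reckoned at the substrate charged, was 1.52 h, shorter than the 11.6 h by the reaction to over-reaction product, and target stood at 4.87 % of the charge at 20.0 h, below 15.3 %, beside side product at 29.6 %.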